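## Retrosynthetic overview

1. The diaryl ether C–O bond is not made by Ullmann or SNAr coupling. It arises by formal O-insertion into a benzophenone: the target comes from water-induced C–C fragmentation (retro-Claisen with rearomatisation) of a spiro-grisadienedione.
2. The spiro-grisadienedione comes from biomimetic oxidative dearomatising spiroetherification of the benzophenone monochlorosulochrin.
3. Monochlorosulochrin comes from de novo construction of ring A. A regioselective Diels–Alder/aromatisation of an aroylpropiolate with 1,1-dimethoxy-3-silyloxybutadiene delivers 3-OMe and 5-OH already differentiated.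
4. The aroylpropiolate comes from orcinol (ring B) by bis-MOM protection, directed ortho-metalation/formylation, chlorination of the symmetric aldehyde, propiolate addition and oxidation.
5. Ring order: ring B is bought, ring A is formed by cycloaddition, and the spiro-furanone ring is formed third and deliberately opened in the last step.

Assumption: the target SMILES holds no stereocentre and the diaryl ether axis is not configurationally stable. The compound is therefore achiral and no asymmetric step is needed. The two chiral intermediates (the propargylic alcohol and the spirodienone) are carried as racemates and lose their stereocentres later.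

## Route

Step 1
Reactants: 1 orcinol (5-methylbenzene-1,3-diol)
Product: 2 1,3-bis(methoxymethoxy)-5-methylbenzene
Conditions: MOMCl (2.5 equiv), i-Pr2NEt (3 equiv), CH2Cl2, 0 °C to rt
Reagents that add atoms: chloromethyl methyl ether (MOMCl), COCCl
Why: Williamson-type O-alkylation of both phenols with the very reactive α-chloro ether gives the bis-acetal, which protects the phenols and supplies two cooperating directing groups for step 2.

Step 2
Reactants: 2 1,3-bis(methoxymethoxy)-5-methylbenzene
Product: 4 2,6-bis(methoxymethoxy)-4-methylbenzaldehyde, via aryllithium 3 (not isolated)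
Conditions: n-BuLi (1.1 equiv), THF, 0 °C, 1 h; DMF (2 equiv), 0 °C to rt; H2O
Reagents that add atoms: N,N-dimethylformamide, CN(C)C=O
Why: Directed ortho-metalation followed by Bouveault-type formylation works because the C–H flanked by the two OMOM groups is the most acidic and best chelated site, so the aldehyde carbon lands between the two oxygens.

Step 3
Reactants: 4 2,6-bis(methoxymethoxy)-4-methylbenzaldehyde
Product: 5 3-chloro-2,6-bis(methoxymethoxy)-4-methylbenzaldehyde
Conditions: NCS (1.05 equiv), DMF, 40 °C, dark
Reagents that add atoms: N-chlorosuccinimide, O=C1CCC(=O)N1Cl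
Why: In this electrophilic aromatic chlorination C3 and C5 of the symmetric aldehyde are equivalent, are the only free ring positions and are each ortho/para to the two alkoxy groups, so one monochloride forms and the first chlorine slows a second substitution.

Step 4
Reactants: 5 3-chloro-2,6-bis(methoxymethoxy)-4-methylbenzaldehyde; 6 methyl propiolate
Product: 8 methyl (±)-4-[3-chloro-2,6-bis(methoxymethoxy)-4-methylphenyl]-4-hydroxybut-2-ynoate, via lithium methyl propiolate 7 (not isolated)
Conditions: 6 (1.3 equiv), LiHMDS (1.25 equiv), THF, −78 °C; then 5, −78 °C; AcOH quench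
Reagents that add atoms: none
Why: This is a 1,2-addition of a lithium acetylide to an aldehyde at −78 °C, where lithium methyl propiolate is stable, and the new carbinol stereocentre forms as a racemate and is erased by the oxidation in step 5.

Step 5
Reactants: 8 methyl (±)-4-[3-chloro-2,6-bis(methoxymethoxy)-4-methylphenyl]-4-hydroxybut-2-ynoate
Product: 9 methyl 4-[3-chloro-2,6-bis(methoxymethoxy)-4-methylphenyl]-4-oxobut-2-ynoate
Conditions: activated MnO2 (15 equiv), CH2Cl2, rt; filtration
Reagents that add atoms: none
Why: Activated MnO2 oxidation of a benzylic-propargylic alcohol runs under neutral conditions that leave the MOM acetals, the aryl chloride and the electrophilic ynoate untouched and needs only filtration as work-up.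

Step 6
Reactants: 10 acetyl chloride; 11 1,1-dimethoxyethene (ketene dimethyl acetal)
Product: 12 4,4-dimethoxybut-3-en-2-one
Conditions: Et3N (1.2 equiv), Et2O, 0 °C to rt
Reagents that add atoms: none
Why: In this C-acylation of an electron-rich ketene acetal (McElvain-type acylation) the nucleophilic CH2 carbon attacks the acid chloride and the amine takes up HCl, so the acylketene acetal survives instead of being demethylated.

Step 7
Reactants: 12 4,4-dimethoxybut-3-en-2-one
Product: 13 1,1-dimethoxy-3-(trimethylsilyloxy)buta-1,3-diene
Conditions: TMSOTf (1.1 equiv), Et3N (1.5 equiv), Et2O, 0 °C; pentane extraction, used freshly distilled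
Reagents that add atoms: trimethylsilyl trifluoromethanesulfonate, C[Si](C)(C)OS(=O)(=O)C(F)(F)F
Why: Soft enolisation and O-silylation of the methyl ketone (the way Danishefsky-type dienes are made) can occur only at the CH3 group and gives the 2-silyloxydiene.

Step 8
Reactants: 9 methyl 4-[3-chloro-2,6-bis(methoxymethoxy)-4-methylphenyl]-4-oxobut-2-ynoate; 13 1,1-dimethoxy-3-(trimethylsilyloxy)buta-1,3-diene
Product: 16 methyl 2-(3-chloro-2,6-dihydroxy-4-methylbenzoyl)-5-hydroxy-3-methoxybenzoate (monochlorosulochrin), via Diels-Alder cycloadduct 14 (not isolated), via bis-MOM benzophenone 15 (not isolated)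
Conditions: 13 (2 equiv), PhMe, rt to 70 °C; then MeOH, conc. HCl (cat.), 45 °C
Reagents that add atoms: none
Why: In this regioselective normal-electron-demand Diels–Alder reaction with aromatisation (Danishefsky–Brassard type benzannulation) the nucleophilic CH2 terminus of 13 bonds to the alkyne carbon β to the aryl ketone (the stronger acceptor), which is the carbon bearing CO2Me, so the acetal carbon ends next to the aroyl group, loss of MeOH gives the arene with 3-OMe and 5-OH already differentiated, and HCl/MeOH then removes the silyl group and both MOM acetals.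

Step 9
Reactants: 16 monochlorosulochrin
Product: 17 methyl (±)-5-chloro-4-hydroxy-6'-methoxy-6-methyl-3,4'-dioxo-3H-spiro[1-benzofuran-2,1'-cyclohexa-2',5'-diene]-2'-carboxylate
Conditions: PhI(OAc)2 (1.05 equiv), (CF3)2CHOH, 0 °C, 20 min, no base
Reagents that add atoms: none
Why: In this hypervalent-iodine oxidative phenol dearomatisation with 5-exo spiroetherification (the biomimetic sulochrin-to-grisadienedione phenol coupling) PhI(OAc)2 engages the unhindered, non-chelated ring-A phenol, and under neutral conditions its para carbon is attacked by the ring-B OH para to chlorine, which is the more nucleophilic and less hindered one while the more acidic chlorine-flanked OH keeps the hydrogen bond to the ketone; the spiro stereocentre forms as a racemate and is erased in step 10.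

Step 10
Reactants: 17 methyl (±)-5-chloro-4-hydroxy-6'-methoxy-6-methyl-3,4'-dioxo-3H-spiro[1-benzofuran-2,1'-cyclohexa-2',5'-diene]-2'-carboxylate
Product: 18 isodihydromaldoxin, 3-chloro-2-hydroxy-6-[4-hydroxy-2-methoxy-6-(methoxycarbonyl)phenoxy]-4-methylbenzoic acid
Conditions: conc. H2SO4, 0 °C, 15 min; pour onto ice
Reagents that add atoms: water, O
Why: In this acid-promoted retro-Claisen type C–C fragmentation of the grisadienedione (the geodin-to-geodin-hydrate cleavage) the protonated dienone is a phenol in disguise and leaves from the ketone carbon with rearomatisation, water turns that carbon into the CO2H group, the aryl–O bond made in step 9 remains as the diaryl ether, and xanthone closure or dienone–phenol shifts are blocked because both positions next to the ether carbon of ring A are substituted.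

## Compound list

1 | orcinol (5-methylbenzene-1,3-diol) | Cc1cc(O)cc(O)c1 | starting material
2 | 1,3-bis(methoxymethoxy)-5-methylbenzene | COCOc1cc(C)cc(OCOC)c1 | intermediate
3 | [2,6-bis(methoxymethoxy)-4-methylphenyl]lithium (not isolated) | [Li]c1c(OCOC)cc(C)cc1OCOC | intermediate
4 | 2,6-bis(methoxymethoxy)-4-methylbenzaldehyde | COCOc1cc(C)cc(OCOC)c1C=O | intermediate
5 | 3-chloro-2,6-bis(methoxymethoxy)-4-methylbenzaldehyde | COCOc1cc(C)c(Cl)c(OCOC)c1C=O | intermediate
6 | methyl propiolate | C#CC(=O)OC | starting material
7 | lithium methyl propiolate (not isolated) | [Li]C#CC(=O)OC | intermediate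
8 | methyl (±)-4-[3-chloro-2,6-bis(methoxymethoxy)-4-methylphenyl]-4-hydroxybut-2-ynoate (racemic) | COCOc1cc(C)c(Cl)c(OCOC)c1C(O)C#CC(=O)OC | intermediate
9 | methyl 4-[3-chloro-2,6-bis(methoxymethoxy)-4-methylphenyl]-4-oxobut-2-ynoate | COCOc1cc(C)c(Cl)c(OCOC)c1C(=O)C#CC(=O)OC | intermediate
10 | acetyl chloride | CC(=O)Cl | starting material
11 | 1,1-dimethoxyethene | C=C(OC)OC | starting material
12 | 4,4-dimethoxybut-3-en-2-one | CC(=O)C=C(OC)OC | intermediate
13 | 1,1-dimethoxy-3-(trimethylsilyloxy)buta-1,3-diene | C=C(O[Si](C)(C)C)C=C(OC)OC | intermediate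
14 | methyl 2-[3-chloro-2,6-bis(methoxymethoxy)-4-methylbenzoyl]-3,3-dimethoxy-5-(trimethylsilyloxy)cyclohexa-1,4-diene-1-carboxylate (not isolated) | COC(=O)C1=C(C(=O)c2c(OCOC)cc(C)c(Cl)c2OCOC)C(OC)(OC)C=C(O[Si](C)(C)C)C1 | intermediate
15 | methyl 2-[3-chloro-2,6-bis(methoxymethoxy)-4-methylbenzoyl]-5-hydroxy-3-methoxybenzoate (not isolated) | COC(=O)c1cc(O)cc(OC)c1C(=O)c1c(OCOC)cc(C)c(Cl)c1OCOC | intermediate
16 | methyl 2-(3-chloro-2,6-dihydroxy-4-methylbenzoyl)-5-hydroxy-3-methoxybenzoate (monochlorosulochrin) | COC(=O)c1cc(O)cc(OC)c1C(=O)c1c(O)cc(C)c(Cl)c1O | intermediate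
17 | methyl (±)-5-chloro-4-hydroxy-6'-methoxy-6-methyl-3,4'-dioxo-3H-spiro[1-benzofuran-2,1'-cyclohexa-2',5'-diene]-2'-carboxylate (racemic) | COC(=O)C1=CC(=O)C=C(OC)C12Oc3cc(C)c(Cl)c(O)c3C2=O | intermediate
18 | isodihydromaldoxin (achiral) | COC(=O)c1cc(O)cc(OC)c1Oc1cc(C)c(Cl)c(O)c1C(=O)O | target

## Step count and risk

Total step count: 10.
Longest linear sequence: 8 steps (steps 1–5 and 8–10). Steps 6–7 make the diene in a side branch.

**Step 9 is the most likely to fail.** Closure through the chlorine-flanked OH would give the 7-chloro spiro isomer, and ring B could be over-oxidised.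

The fallback sets out from 16 and comes back at 17. It replaces substrate control by protecting-group control.
- TBSCl (2.1 equiv) and imidazole in DMF silylate the ring-A phenol and the ring-B phenol that has only one ortho substituent, giving the bis-silyl ether F1.
- The remaining OH, wedged between Cl and the aroyl group, is capped with the small electrophile MOMCl (i-Pr2NEt, CH2Cl2, reflux) to give the fully protected benzophenone F2.
- TBAF/AcOH (THF, 0 °C) frees the two silylated phenols to give the mono-MOM benzophenone F3, in which only the desired oxygen can close.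
- PhI(OAc)2 in (CF3)2CHOH gives the MOM-protected spirodienone F4.
- TFA in wet CH2Cl2 (0 °C) removes the MOM group and delivers 17.

**Step 8 is second.** Two acceptors compete for control of the regiochemistry, and a tetra-ortho-substituted benzophenone is formed in the cycloaddition.

The fallback sets out from 5, uses diene 13, and comes back at 15. It uses a dienophile that has only one acceptor and raises the oxidation level afterwards.
- Lithiated 3,3-diethoxyprop-1-yne (n-BuLi, THF, −78 °C) adds to 5 to give the propargylic alcohol F5.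
- MnO2 gives the ynone acetal F6, which is polarised by the ketone alone.
- Cycloaddition with 13 (PhMe, 110 °C) gives the cycloadduct F7.
- With PPTS in wet acetone, F7 loses methanol, the silyl group and the acetal to give the keto aldehyde F8.
- Pinnick oxidation (NaClO2, NaH2PO4, 2-methylbut-2-ene) gives the keto acid F9.
- TMSCHN2 (PhMe/MeOH, 0 °C) esterifies the acid to 15, which is deprotected as in the second stage of step 8.

**Step 10 is third.** Sulfonation of the electron-rich rings, ester hydrolysis or decarboxylation could occur in sulfuric acid.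

The fallback sets out from 17 and comes back at 18. It opens the spiro ketone with an alkoxide instead of acid and water, and frees the acid under neutral conditions.
- Lithium allyloxide (2.1 equiv, THF, −40 to 0 °C) first deprotonates the phenol. It then attacks the strained α-aryloxy ketone, and the irreversible rearomatising retro-Claisen cleavage gives the allyl ester F10.
- Pd(PPh3)4 (cat.) and morpholine (THF, rt) remove the allyl group without touching the methyl ester or the aryl chloride, giving 18.

## Further compounds

F1 | step 9 | methyl 5-(tert-butyldimethylsilyloxy)-2-[6-(tert-butyldimethylsilyloxy)-3-chloro-2-hydroxy-4-methylbenzoyl]-3-methoxybenzoate | COC(=O)c1cc(O[Si](C)(C)C(C)(C)C)cc(OC)c1C(=O)c1c(O[Si](C)(C)C(C)(C)C)cc(C)c(Cl)c1O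
F2 | step 9 | methyl 5-(tert-butyldimethylsilyloxy)-2-[6-(tert-butyldimethylsilyloxy)-3-chloro-2-(methoxymethoxy)-4-methylbenzoyl]-3-methoxybenzoate | COC(=O)c1cc(O[Si](C)(C)C(C)(C)C)cc(OC)c1C(=O)c1c(O[Si](C)(C)C(C)(C)C)cc(C)c(Cl)c1OCOC
F3 | step 9 | methyl 2-[3-chloro-6-hydroxy-2-(methoxymethoxy)-4-methylbenzoyl]-5-hydroxy-3-methoxybenzoate | COC(=O)c1cc(O)cc(OC)c1C(=O)c1c(O)cc(C)c(Cl)c1OCOC
F4 | step 9 | methyl (±)-5-chloro-6'-methoxy-4-(methoxymethoxy)-6-methyl-3,4'-dioxo-3H-spiro[1-benzofuran-2,1'-cyclohexa-2',5'-diene]-2'-carboxylate | COC(=O)C1=CC(=O)C=C(OC)C12Oc3cc(C)c(Cl)c(OCOC)c3C2=O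
F5 | step 8 | (±)-1-[3-chloro-2,6-bis(methoxymethoxy)-4-methylphenyl]-4,4-diethoxybut-2-yn-1-ol | CCOC(OCC)C#CC(O)c1c(OCOC)cc(C)c(Cl)c1OCOC
F6 | step 8 | 1-[3-chloro-2,6-bis(methoxymethoxy)-4-methylphenyl]-4,4-diethoxybut-2-yn-1-one | CCOC(OCC)C#CC(=O)c1c(OCOC)cc(C)c(Cl)c1OCOC
F7 | step 8 | [3-chloro-2,6-bis(methoxymethoxy)-4-methylphenyl][2-(diethoxymethyl)-6,6-dimethoxy-4-(trimethylsilyloxy)cyclohexa-1,4-dien-1-yl]methanone | CCOC(OCC)C1=C(C(=O)c2c(OCOC)cc(C)c(Cl)c2OCOC)C(OC)(OC)C=C(O[Si](C)(C)C)C1
F8 | step 8 | 2-[3-chloro-2,6-bis(methoxymethoxy)-4-methylbenzoyl]-5-hydroxy-3-methoxybenzaldehyde | O=Cc1cc(O)cc(OC)c1C(=O)c1c(OCOC)cc(C)c(Cl)c1OCOC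
F9 | step 8 | 2-[3-chloro-2,6-bis(methoxymethoxy)-4-methylbenzoyl]-5-hydroxy-3-methoxybenzoic acid | OC(=O)c1cc(O)cc(OC)c1C(=O)c1c(OCOC)cc(C)c(Cl)c1OCOC
F10 | step 10 | prop-2-enyl 3-chloro-2-hydroxy-6-[4-hydroxy-2-methoxy-6-(methoxycarbonyl)phenoxy]-4-methylbenzoate | COC(=O)c1cc(O)cc(OC)c1Oc1cc(C)c(Cl)c(O)c1C(=O)OCC=C
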